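Assumption: the target is taken exactly as drawn, i.e. a 2,3-cis (2S,3R) dihydrobenzofuran whose C3 carboxyl is esterified by O5 of natural (3R,4S,5R)-shikimic acid.

## Retrosynthetic overview

1. Target ⇐ one acidolysis of a fully protected cis-ester (MOM ether, two acetonides, tert-butyl and PMB esters).
2. cis-Ester ⇐ photo-Wolff ring contraction of a 2-aryl-3-diazochroman-4-one (1,2-shift of aryl carbon C4a, pyranone → dihydrofuran); the ketene is captured by the free 5-OH of a 3,4-O-isopropylidene shikimate and C3 is set by protonation anti to the C2 aryl group.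
3. Diazo ketone ⇐ (2S)-flavanone ⇐ Pd-catalysed asymmetric conjugate arylation of a 5-alkenylchromone; the chromone comes from catechol acetonide (ortho-lithiation/acetylation, enaminone cyclisation) and ketone-directed C5–H olefination with tert-butyl acrylate.
4. Shikimate alcohol ⇐ furan + acryloyl imide (Cu–box Diels–Alder), transesterification/E1cB bridge opening, OsO4, acetonide.
5. Ring order: chromone pyranone → chiral flavanone; shikimate cyclohexene in parallel; the dihydrofuran last, by contraction of the pyranone.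

## Route

Step 1
Reactants: 1 2,2-dimethyl-1,3-benzodioxole; 2 N-methoxy-N-methylacetamide
Product: 4 1-(2,2-dimethyl-1,3-benzodioxol-4-yl)ethan-1-one, via 4-lithio ketal 3 (not isolated)
Conditions: s-BuLi (1.1 equiv), TMEDA, THF, −78 °C; then 2, −78 → 0 °C; aq NH4Cl
Reagents that add atoms: none
Why: Directed ortho-metalation: the ketal oxygens direct lithiation only to the flanking C4–H, and the chelated Weinreb adduct collapses to the methyl ketone on work-up, so a single 1,2,3-trisubstituted arene results.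

Step 2
Reactants: 4 1-(2,2-dimethyl-1,3-benzodioxol-4-yl)ethan-1-one; 5 N,N-dimethylformamide dimethyl acetal
Product: 7 8-hydroxy-4H-chromen-4-one, via enaminone 6 (not isolated)
Conditions: 5 (2 equiv), toluene, 100 °C; evaporate; TFA/H2O (9:1), 50 °C
Reagents that add atoms: none
Why: Enaminone chromone synthesis: condensation with the amide acetal gives the β-aminoenone, and aqueous acid then hydrolyses the aryl ketal so that the phenol ortho to the carbonyl closes by addition–elimination (loss of Me2NH), leaving the C8 hydroxyl free.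

Step 3
Reactants: 7 8-hydroxy-4H-chromen-4-one
Product: 8 8-(methoxymethoxy)-4H-chromen-4-one
Conditions: MOMCl (1.3 equiv), K2CO3, acetone, 0 °C → rt
Reagents that add atoms: chloromethyl methyl ether, COCCl
Why: Williamson etherification of the only phenol; the MOM ether tolerates the later organometallic, basic and photochemical steps and falls in the final acidolysis.

Step 4
Reactants: 8 8-(methoxymethoxy)-4H-chromen-4-one; 9 tert-butyl acrylate
Product: 10 tert-butyl (E)-3-[8-(methoxymethoxy)-4-oxo-4H-chromen-5-yl]prop-2-enoate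
Conditions: [Cp*RhCl2]2 (2.5 mol%), AgSbF6 (10 mol%), Cu(OAc)2 (2.1 equiv), DCE, 100 °C
Reagents that add atoms: none
Why: Ketone-directed Rh(III) oxidative C–H olefination (Fujiwara–Moritani type): the C4 carbonyl steers cyclometalation to the peri C5–H, the established site for chromones, and acrylate insertion/β-hydride elimination gives the E-enoate.

Step 5
Reactants: 1 2,2-dimethyl-1,3-benzodioxole
Product: 11 5-bromo-2,2-dimethyl-1,3-benzodioxole
Conditions: NBS (1.05 equiv), MeCN, 0 °C → rt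
Reagents that add atoms: N-bromosuccinimide, O=C1CCC(=O)N1Br
Why: Electrophilic aromatic bromination of the electron-rich ketal goes para to a ring oxygen, i.e. only to C5.

Step 6
Reactants: 11 5-bromo-2,2-dimethyl-1,3-benzodioxole
Product: 13 (2,2-dimethyl-1,3-benzodioxol-5-yl)boronic acid, via 5-lithio ketal 12 (not isolated)
Conditions: n-BuLi, THF, −78 °C; B(Oi-Pr)3, −78 °C → rt; aq NH4Cl
Reagents that add atoms: triisopropyl borate, CC(C)OB(OC(C)C)OC(C)C; water, O
Why: Bromine–lithium exchange, borate trapping and mild hydrolysis is the standard boronic acid synthesis, and the neutral work-up keeps the ketal.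

Step 7
Reactants: 10 tert-butyl (E)-3-[8-(methoxymethoxy)-4-oxo-4H-chromen-5-yl]prop-2-enoate; 13 (2,2-dimethyl-1,3-benzodioxol-5-yl)boronic acid
Product: 14 tert-butyl (E)-3-[(2S)-2-(2,2-dimethyl-1,3-benzodioxol-5-yl)-8-(methoxymethoxy)-4-oxo-3,4-dihydro-2H-chromen-5-yl]prop-2-enoate
Conditions: Pd(OCOCF3)2 (5 mol%), (R)-t-BuPyOx (6 mol%), NH4PF6 (30 mol%), H2O (5 equiv), 13 (2 equiv), DCE, 50 °C
Reagents that add atoms: none
Why: Pd(II)/pyridine-oxazoline-catalysed asymmetric conjugate addition of an arylboronic acid to a chromone (Hayashi–Miyaura-type 1,4-arylation) creates C2, the (R)-ligand being chosen by analogy with the (S)-ligand/(R)-product relationship of cyclic enones to give 2S, while the cationic aryl-Pd species should insert the cis-enone of the pyranone faster than the hindered acyclic tert-butyl enoate.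

Step 8
Reactants: 14 the (2S)-flavanone
Product: 16 tert-butyl (E)-3-[(2R)-3-diazo-2-(2,2-dimethyl-1,3-benzodioxol-5-yl)-8-(methoxymethoxy)-4-oxo-3,4-dihydro-2H-chromen-5-yl]prop-2-enoate, via trifluoroacetyl ketone 15 (not isolated)
Conditions: LiHMDS, THF, −78 °C; CF3CO2CH2CF3, −78 °C; aq NH4Cl; then p-ABSA, Et3N, MeCN, 0 °C → rt
Reagents that add atoms: 4-acetamidobenzenesulfonyl azide, CC(=O)Nc1ccc(cc1)S(=O)(=O)N=[N+]=[N-] (the two diazo nitrogens); 2,2,2-trifluoroethyl trifluoroacetate, O=C(OCC(F)(F)F)C(F)(F)F (CF3CO group of intermediate 15 only)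
Why: Regitz diazo transfer in its detrifluoroacetylative (Danheiser) form: kinetic enolisation at −78 °C and Claisen trifluoroacetylation activate C3 so that sulfonyl azide/Et3N transfers N2 with loss of the CF3CO group, C2 keeping its geometry (its descriptor becomes R only through CIP priorities).

Step 9
Reactants: 17 1,3-oxazolidin-2-one; 18 acryloyl chloride
Product: 20 3-(prop-2-enoyl)-1,3-oxazolidin-2-one, via magnesium amide 19 (not isolated)
Conditions: MeMgBr (1.0 equiv), THF, 0 °C; then 18, −78 → 0 °C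
Reagents that add atoms: none
Why: N-acylation of the oxazolidinone magnesium salt by the acid chloride (nucleophilic acyl substitution) gives the two-point-binding dienophile without amine-induced polymerisation.

Step 10
Reactants: 20 3-(prop-2-enoyl)-1,3-oxazolidin-2-one; 21 furan
Product: 22 3-{[(1R,2R,4R)-7-oxabicyclo[2.2.1]hept-5-en-2-yl]carbonyl}-1,3-oxazolidin-2-one (endo)
Conditions: [Cu((R,R)-t-Bu-box)](SbF6)2 (5 mol%), furan (10 equiv), CH2Cl2, −78 °C; recrystallise the endo isomer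
Reagents that add atoms: none
Why: Cu(II)–bis(oxazoline)-catalysed enantioselective Diels–Alder reaction: furan attacks the chelated acryloyl imide on the face left open by the tert-butyl groups, the (R,R)-ligand giving the (1R,2R,4R)-endo adduct whose C4 bridgehead becomes shikimate C5, and crystallisation removes the exo isomer.

Step 11
Reactants: 22 the endo Diels–Alder imide
Product: 24 4-methoxybenzyl (5R)-5-hydroxycyclohexa-1,3-diene-1-carboxylate, via bicyclic PMB ester 23 (not isolated)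
Conditions: 4-MeOC6H4CH2OLi (from PMBOH/n-BuLi, 1.3 equiv), THF, −20 °C; then LiHMDS (1.5 equiv), −78 → −20 °C; aq NH4Cl
Reagents that add atoms: 4-methoxybenzyl alcohol, COc1ccc(CO)cc1
Why: Lithium alkoxide transesterification at the exocyclic imide carbonyl (as with LiOBn) followed by ester enolisation and E1cB β-elimination of the strained oxygen bridge gives the dienol with the C–O stereocentre (5R) untouched.

Step 12
Reactants: 24 the (5R)-dienol PMB ester
Product: 25 4-methoxybenzyl (3R,4S,5R)-3,4,5-trihydroxycyclohex-1-ene-1-carboxylate (PMB shikimate)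
Conditions: OsO4 (2 mol%), NMO (1.3 equiv), acetone/H2O (9:1), 0 °C
Reagents that add atoms: N-methylmorpholine N-oxide, C[N+]1([O-])CCOCC1; water, O (both oxygens are delivered through catalytic OsO4, O=[Os](=O)(=O)=O)
Why: Upjohn dihydroxylation: OsO4 adds syn to the electron-richer γ,δ-alkene and anti to the allylic hydroxyl (Kishi's rule), which sets C3 (R) and C4 (S) of natural shikimate.

Step 13
Reactants: 25 PMB shikimate
Product: 26 4-methoxybenzyl (3R,4S,5R)-5-hydroxy-3,4-(isopropylidenedioxy)cyclohex-1-ene-1-carboxylate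
Conditions: Me2C(OMe)2, CSA (5 mol%), acetone, rt
Reagents that add atoms: 2,2-dimethoxypropane, COC(C)(C)OC
Why: Acid-catalysed transketalisation takes the cis-3,4-diol as the unstrained dioxolane and leaves only the C5 hydroxyl free for the coupling.

Step 14
Reactants: 16 the (2R)-3-diazoflavanone; 26 the shikimate acetonide alcohol
Product: 29 4-methoxybenzyl 3,4-O-isopropylidene-5-O-{[(2S,3R)-4-[(E)-3-tert-butoxy-3-oxoprop-1-enyl]-2-(2,2-dimethyl-1,3-benzodioxol-5-yl)-7-(methoxymethoxy)-2,3-dihydro-1-benzofuran-3-yl]carbonyl}shikimate, via ketene 27 (not isolated), via ester enol 28 (not isolated)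
Conditions: 26 (2 equiv), 4 Å MS, CH2Cl2 (0.15 M), 450 nm LEDs, −20 °C; then dark, 0 °C
Reagents that add atoms: none
Why: Proposed new method: visible-light excitation of the s-cis-locked cyclic α-diazo ketone expels N2 with 1,2-shift of the aryl carbon C4a from the carbonyl carbon to C3 (photo-Wolff rearrangement, chromanone-to-dihydrobenzofuran ring contraction); alcohol 26 adds to ketene 27 and the ester enol 28 is C-protonated on the face anti to the C2 aryl group, giving the contra-thermodynamic cis (3R) ester under base-free conditions while C2 is not involved (descriptor back to S by CIP); the closest known chemistry is the photo-Wolff ring contraction of cyclic α-diazo ketones (e.g. 2-diazo-1-tetralones to indane-1-carboxylates) with alcohol capture and kinetic protonation of ketene-derived enols, which to my knowledge has not been shown for 2-aryl-3-diazochroman-4-ones or with a complex secondary alcohol as nucleophile.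

Step 15
Reactants: 29 the fully protected cis-ester
Product: 30 (E)-3-[(2S,3R)-3-({[(1R,5R,6R)-3-carboxy-5,6-dihydroxycyclohex-3-en-1-yl]oxy}carbonyl)-2-(3,4-dihydroxyphenyl)-7-hydroxy-2,3-dihydro-1-benzofuran-4-yl]prop-2-enoic acid (CNP0312618.1)
Conditions: TFA/H2O (95:5), 1,3,5-trimethoxybenzene (6 equiv), 0 °C → rt, 2 h; RP-HPLC (0.1% HCO2H)
Reagents that add atoms: none
Why: Acidolysis (A1/SN1 cleavage of the MOM ether, both acetonides, the tert-butyl and the PMB ester) with an arene cation trap removes all five groups in one base-free operation, so base-induced C3 epimerisation or E1cB opening of the cis-ester is avoided.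

## Compound list

1 | 2,2-dimethyl-1,3-benzodioxole | CC1(C)Oc2ccccc2O1 | starting material
2 | N-methoxy-N-methylacetamide | CC(=O)N(C)OC | starting material
3 | (2,2-dimethyl-1,3-benzodioxol-4-yl)lithium | [Li]c1cccc2OC(C)(C)Oc12 | intermediate (not isolated)
4 | 1-(2,2-dimethyl-1,3-benzodioxol-4-yl)ethan-1-one | CC(=O)c1cccc2OC(C)(C)Oc12 | intermediate
5 | N,N-dimethylformamide dimethyl acetal | COC(OC)N(C)C | starting material
6 | (E)-3-(dimethylamino)-1-(2,2-dimethyl-1,3-benzodioxol-4-yl)prop-2-en-1-one | CN(C)/C=C/C(=O)c1cccc2OC(C)(C)Oc12 | intermediate (not isolated)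
7 | 8-hydroxy-4H-chromen-4-one | O=c1ccoc2c(O)cccc12 | intermediate
8 | 8-(methoxymethoxy)-4H-chromen-4-one | COCOc1cccc2c(=O)ccoc12 | intermediate
9 | tert-butyl acrylate | C=CC(=O)OC(C)(C)C | starting material
10 | tert-butyl (E)-3-[8-(methoxymethoxy)-4-oxo-4H-chromen-5-yl]prop-2-enoate | COCOc1ccc(/C=C/C(=O)OC(C)(C)C)c2c(=O)ccoc12 | intermediate
11 | 5-bromo-2,2-dimethyl-1,3-benzodioxole | CC1(C)Oc2ccc(Br)cc2O1 | intermediate
12 | (2,2-dimethyl-1,3-benzodioxol-5-yl)lithium | [Li]c1ccc2OC(C)(C)Oc2c1 | intermediate (not isolated)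
13 | (2,2-dimethyl-1,3-benzodioxol-5-yl)boronic acid | CC1(C)Oc2ccc(B(O)O)cc2O1 | intermediate
14 | tert-butyl (E)-3-[(2S)-2-(2,2-dimethyl-1,3-benzodioxol-5-yl)-8-(methoxymethoxy)-4-oxo-3,4-dihydro-2H-chromen-5-yl]prop-2-enoate | COCOc1ccc(/C=C/C(=O)OC(C)(C)C)c2C(=O)C[C@@H](c3ccc4OC(C)(C)Oc4c3)Oc12 | intermediate
15 | tert-butyl (E)-3-[(2S)-2-(2,2-dimethyl-1,3-benzodioxol-5-yl)-8-(methoxymethoxy)-4-oxo-3-(trifluoroacetyl)-3,4-dihydro-2H-chromen-5-yl]prop-2-enoate (C3 epimers/enol) | COCOc1ccc(/C=C/C(=O)OC(C)(C)C)c2C(=O)C(C(=O)C(F)(F)F)[C@@H](c3ccc4OC(C)(C)Oc4c3)Oc12 | intermediate (not isolated)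
16 | tert-butyl (E)-3-[(2R)-3-diazo-2-(2,2-dimethyl-1,3-benzodioxol-5-yl)-8-(methoxymethoxy)-4-oxo-3,4-dihydro-2H-chromen-5-yl]prop-2-enoate | COCOc1ccc(/C=C/C(=O)OC(C)(C)C)c2C(=O)C(=[N+]=[N-])[C@@H](c3ccc4OC(C)(C)Oc4c3)Oc12 | intermediate
17 | 1,3-oxazolidin-2-one | O=C1NCCO1 | starting material
18 | acryloyl chloride | C=CC(=O)Cl | starting material
19 | (2-oxo-1,3-oxazolidin-3-yl)magnesium bromide | O=C1OCCN1[Mg]Br | intermediate (not isolated)
20 | 3-(prop-2-enoyl)-1,3-oxazolidin-2-one | C=CC(=O)N1CCOC1=O | intermediate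
21 | furan | c1ccoc1 | starting material
22 | 3-{[(1R,2R,4R)-7-oxabicyclo[2.2.1]hept-5-en-2-yl]carbonyl}-1,3-oxazolidin-2-one (endo) | O1[C@@H]2C[C@@H](C(=O)N3CCOC3=O)[C@H]1C=C2 | intermediate
23 | 4-methoxybenzyl (1R,2R,4R)-7-oxabicyclo[2.2.1]hept-5-ene-2-carboxylate | O1[C@@H]2C[C@@H](C(=O)OCc3ccc(OC)cc3)[C@H]1C=C2 | intermediate (not isolated)
24 | 4-methoxybenzyl (5R)-5-hydroxycyclohexa-1,3-diene-1-carboxylate | O[C@@H]1CC(C(=O)OCc2ccc(OC)cc2)=CC=C1 | intermediate
25 | 4-methoxybenzyl (3R,4S,5R)-3,4,5-trihydroxycyclohex-1-ene-1-carboxylate | O[C@@H]1CC(C(=O)OCc2ccc(OC)cc2)=C[C@@H](O)[C@H]1O | intermediate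
26 | 4-methoxybenzyl (3R,4S,5R)-5-hydroxy-3,4-(isopropylidenedioxy)cyclohex-1-ene-1-carboxylate | O[C@@H]1CC(C(=O)OCc2ccc(OC)cc2)=C[C@H]3OC(C)(C)O[C@@H]13 | intermediate
27 | tert-butyl (E)-3-[(2R)-2-(2,2-dimethyl-1,3-benzodioxol-5-yl)-7-(methoxymethoxy)-3-(oxomethylidene)-2,3-dihydro-1-benzofuran-4-yl]prop-2-enoate (ketene) | COCOc1ccc(/C=C/C(=O)OC(C)(C)C)c2C(=C=O)[C@@H](c3ccc4OC(C)(C)Oc4c3)Oc12 | intermediate (not isolated)
28 | ester enol of 29 (C3=C(OH)O-shikimate, 2R, enol geometry undefined) | COCOc1ccc(/C=C/C(=O)OC(C)(C)C)c2C(=C(O)O[C@@H]5CC(C(=O)OCc6ccc(OC)cc6)=C[C@H]7OC(C)(C)O[C@@H]57)[C@@H](c3ccc4OC(C)(C)Oc4c3)Oc12 | intermediate (not isolated)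
29 | 4-methoxybenzyl 3,4-O-isopropylidene-5-O-{[(2S,3R)-4-[(E)-3-tert-butoxy-3-oxoprop-1-enyl]-2-(2,2-dimethyl-1,3-benzodioxol-5-yl)-7-(methoxymethoxy)-2,3-dihydro-1-benzofuran-3-yl]carbonyl}shikimate (2,3-cis) | COCOc1ccc(/C=C/C(=O)OC(C)(C)C)c2[C@@H](C(=O)O[C@@H]5CC(C(=O)OCc6ccc(OC)cc6)=C[C@H]7OC(C)(C)O[C@@H]57)[C@@H](c3ccc4OC(C)(C)Oc4c3)Oc12 | intermediate
30 | (E)-3-[(2S,3R)-3-({[(1R,5R,6R)-3-carboxy-5,6-dihydroxycyclohex-3-en-1-yl]oxy}carbonyl)-2-(3,4-dihydroxyphenyl)-7-hydroxy-2,3-dihydro-1-benzofuran-4-yl]prop-2-enoic acid | O=C(O)/C=C/c1ccc(O)c2c1[C@@H](C(=O)O[C@@H]1CC(C(=O)O)=C[C@@H](O)[C@H]1O)[C@@H](c1ccc(O)c(O)c1)O2 | target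

## Step count and risks

Total steps: 15. Longest linear sequence: 8 (steps 1, 2, 3, 4, 7, 8, 14, 15).

The three steps most likely to fail:

Step 14 (the proposed photo-Wolff contraction with cis-selective capture). The risks are 1,2-H shift to the flavone, O–H insertion, and slow capture of the hindered ketene. The fallback uses known chemistry, sets out from flavanone 14 and returns at 29. Oxidative ring contraction of the flavanone with PhI(OH)OTs in HC(OMe)3 (iodine(III)-induced 1,2-aryl shift, known for flavanones) gives the trans methyl ester F1. Me3SnOH (DCE, 70 °C) cleaves only the methyl ester to the trans acid F2, and Ghosez's reagent converts it into the acid chloride F3. Dehydrochlorination with i-Pr2NEt at −78 °C in the presence of 26 regenerates ketene 27 (the classical acyl chloride route to ketenes), which is captured and protonated through 28 as in step 14 to give 29.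

Step 7 (chemoselectivity of the chromone over the enoate, and ee on a 5-substituted chromone). The fallback sets out from chromone 8 and returns at 14. Chromone 8 is arylated first with 13 under the same Pd/(R)-t-BuPyOx conditions, where no second acceptor is present, to give the simple (2S)-flavanone F4. Acrylate 9 is then introduced by ketone-directed Ru(II)-catalysed C5–H alkenylation ([RuCl2(p-cymene)]2, AgSbF6, Cu(OAc)2, DCE, 100 °C), which gives 14.

Step 15 (the aryl acetonide needs about 95% TFA, which may ionise the unmasked 4-hydroxybenzylic C2–O bond and erode the cis configuration). The fallback changes the catechol protection, sets out from chromone 10 and returns at target 30. Catechol with MOMCl/i-Pr2NEt gives 1,2-bis(methoxymethoxy)benzene F5, and NBS gives 4-bromo-1,2-bis(methoxymethoxy)benzene F6. n-BuLi gives [3,4-bis(methoxymethoxy)phenyl]lithium F7, and B(Oi-Pr)3 then gives [3,4-bis(methoxymethoxy)phenyl]boronic acid F8. This acid replaces 13 in step 7 with chromone 10 to give the tris-MOM flavanone F9. Steps 8 and 14 are repeated through the trifluoroacetyl ketone F10, the diazo ketone F11, the ketene F12 and the ester enol F13 to the coupled tris-MOM ester F14. That ester is unmasked with only TFA/CH2Cl2 (1:4) and 1,3,5-trimethoxybenzene at 0 °C to give 30.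

Further compounds

F1 | step 14 | tert-butyl (E)-3-[(2S,3S)-2-(2,2-dimethyl-1,3-benzodioxol-5-yl)-3-(methoxycarbonyl)-7-(methoxymethoxy)-2,3-dihydro-1-benzofuran-4-yl]prop-2-enoate (trans) | COCOc1ccc(/C=C/C(=O)OC(C)(C)C)c2[C@H](C(=O)OC)[C@@H](c3ccc4OC(C)(C)Oc4c3)Oc12
F2 | step 14 | (2S,3S)-4-[(E)-3-tert-butoxy-3-oxoprop-1-enyl]-2-(2,2-dimethyl-1,3-benzodioxol-5-yl)-7-(methoxymethoxy)-2,3-dihydro-1-benzofuran-3-carboxylic acid | COCOc1ccc(/C=C/C(=O)OC(C)(C)C)c2[C@H](C(=O)O)[C@@H](c3ccc4OC(C)(C)Oc4c3)Oc12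
F3 | step 14 | tert-butyl (E)-3-[(2S,3S)-3-(chlorocarbonyl)-2-(2,2-dimethyl-1,3-benzodioxol-5-yl)-7-(methoxymethoxy)-2,3-dihydro-1-benzofuran-4-yl]prop-2-enoate | COCOc1ccc(/C=C/C(=O)OC(C)(C)C)c2[C@H](C(=O)Cl)[C@@H](c3ccc4OC(C)(C)Oc4c3)Oc12
F4 | step 7 | (2S)-2-(2,2-dimethyl-1,3-benzodioxol-5-yl)-8-(methoxymethoxy)-2,3-dihydro-4H-chromen-4-one | COCOc1cccc2C(=O)C[C@@H](c3ccc4OC(C)(C)Oc4c3)Oc12
F5 | step 15 | 1,2-bis(methoxymethoxy)benzene | COCOc1ccccc1OCOC
F6 | step 15 | 4-bromo-1,2-bis(methoxymethoxy)benzene | COCOc1ccc(Br)cc1OCOC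
F7 | step 15 | [3,4-bis(methoxymethoxy)phenyl]lithium | [Li]c1ccc(OCOC)c(OCOC)c1
F8 | step 15 | [3,4-bis(methoxymethoxy)phenyl]boronic acid | COCOc1ccc(B(O)O)cc1OCOC
F9 | step 15 | tert-butyl (E)-3-[(2S)-2-[3,4-bis(methoxymethoxy)phenyl]-8-(methoxymethoxy)-4-oxo-3,4-dihydro-2H-chromen-5-yl]prop-2-enoate | COCOc1ccc(/C=C/C(=O)OC(C)(C)C)c2C(=O)C[C@@H](c3ccc(OCOC)c(OCOC)c3)Oc12
F10 | step 15 | tert-butyl (E)-3-[(2S)-2-[3,4-bis(methoxymethoxy)phenyl]-8-(methoxymethoxy)-4-oxo-3-(trifluoroacetyl)-3,4-dihydro-2H-chromen-5-yl]prop-2-enoate | COCOc1ccc(/C=C/C(=O)OC(C)(C)C)c2C(=O)C(C(=O)C(F)(F)F)[C@@H](c3ccc(OCOC)c(OCOC)c3)Oc12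
F11 | step 15 | tert-butyl (E)-3-[(2R)-2-[3,4-bis(methoxymethoxy)phenyl]-3-diazo-8-(methoxymethoxy)-4-oxo-3,4-dihydro-2H-chromen-5-yl]prop-2-enoate | COCOc1ccc(/C=C/C(=O)OC(C)(C)C)c2C(=O)C(=[N+]=[N-])[C@@H](c3ccc(OCOC)c(OCOC)c3)Oc12
F12 | step 15 | tert-butyl (E)-3-[(2R)-2-[3,4-bis(methoxymethoxy)phenyl]-7-(methoxymethoxy)-3-(oxomethylidene)-2,3-dihydro-1-benzofuran-4-yl]prop-2-enoate (ketene) | COCOc1ccc(/C=C/C(=O)OC(C)(C)C)c2C(=C=O)[C@@H](c3ccc(OCOC)c(OCOC)c3)Oc12
F13 | step 15 | ester enol of F14 (C3=C(OH)O-shikimate, enol geometry undefined) | COCOc1ccc(/C=C/C(=O)OC(C)(C)C)c2C(=C(O)O[C@@H]5CC(C(=O)OCc6ccc(OC)cc6)=C[C@H]7OC(C)(C)O[C@@H]57)[C@@H](c3ccc(OCOC)c(OCOC)c3)Oc12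
F14 | step 15 | 4-methoxybenzyl 3,4-O-isopropylidene-5-O-{[(2S,3R)-2-[3,4-bis(methoxymethoxy)phenyl]-4-[(E)-3-tert-butoxy-3-oxoprop-1-enyl]-7-(methoxymethoxy)-2,3-dihydro-1-benzofuran-3-yl]carbonyl}shikimate | COCOc1ccc(/C=C/C(=O)OC(C)(C)C)c2[C@@H](C(=O)O[C@@H]5CC(C(=O)OCc6ccc(OC)cc6)=C[C@H]7OC(C)(C)O[C@@H]57)[C@@H](c3ccc(OCOC)c(OCOC)c3)Oc12
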